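- Of the amounts charged, E is 1.5 M in both runs, and the south run holds less G than the west run: 0.75 equiv against 1.5 equiv in the west run, which is the flask asked about.

| setting | west | south | flask |
|---|---|---|---|
| E | 1.5 M | 1.5 M | 1.5 M |
| G | 1.5 equiv | 0.75 equiv | 1.50 equiv |
| remark | the very flask that is asked about, followed so far | run made earlier |  |
| time |  |  | 2.0 min |
| volume of the second phase over the first |  |  | 1.0 |

| run | time / s | J / % | E / % |
|---|---|---|---|
| west | 10.0 | 3.9 | 98.3 |
| west | 20.0 | 3.8 | 97.4 |
| west | 30.0 | 7.2 | 93.0 |
| west | 50.0 | 15.0 | 84.7 |
| south | 10.0 | 0 | 100.1 |
| south | 20.0 | 2.5 | 97.4 |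
| south | 30.0 | 5.2 | 96.3 |
| south | 50.0 | 6.7 | 92.5 |

(scatter of a reading: 1 percentage point)

- J at 2.0 min, in percent of the E charged
- the change that raises the amount of J at 2.0 min, in percent of the E charged most ("none" if none brings more than 2 percentage points) (larch / cedar / none)
- amount of J at 2.0 min, in percent of the E charged, after larch

- larch: doubling the transfer coefficient of G, all else as stated
- cedar: doubling the amount of G, all else as stated

- Neither run is near an end state: at 50.0 s the west run has 15.0% of J and 84.7% of E, the south run 6.7% of J and 92.5% of E.
- Call the pace, J at the last reading over the time of that reading, an average initial rate as a share of the E charged: the west run reads 0.180 /min, the south run 0.0804 /min.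
- As a reading with a scatter of 1 percentage point, the west run has about twice the J of the south run, on twice the G.
- My own reckoning carries the west pace to 2.0 min in a straight line and gets 36.0%. E must still fall, so I take this as an upper mark for J.
- The forecast is lower than that mark: 30%, with cedar as the best change and 42% after larch, holding that “the rate is roughly first order in the G charged”.

- The flask gives 26.6% of J at 2.0 min, cedar is the best change with a gain of 16 points, and larch gives 33.1%, below the forecast's 42%. Beside the J, equal to 0.399 M, the flask holds more D, 0.682 M. Its average pace to 2.0 min is 0.133 /min, slower than the early 0.180 /min.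

    Q ⇌ G, rate k1*([Q] - [G]/K1) per volume of the first phase (partition coefficient = 4.30, kL = 0.0360 /s)
    E + Q → J (k = 0.0330 /M/s)
    Q + J → X (k = 0.0130 /M/s)
    Q → D (k = 0.0670 /s)

- At 80 s, the same flask read earlier, the pace gives 24.0% as the upper mark. The computed J there is 20.4%.

The numbers in the tables were computed for an exercise.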